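The quaterphenyl is cut at both biaryl bonds of ring B, b1–a1 and b5–c1. These two carbons flank the b6 oxygen, and the only ring B hydrogen (b3) lies para to it, so a b6 phenol can take rings C and A one after the other by oxygen-directed ligand coupling from tetravalent aryllead reagents, which act as aryl cation equivalents toward an electron-rich phenol. One flask thus joins three phloroglucinol-derived pieces: 3,5-dimethoxyphenol, 2,4,6-trimethoxyphenyllead triacetate and a ring C/D bromobiaryllead triacetate, the last built from the symmetric tribromide of trimethoxybenzene so that no halogen differentiation is needed. A single BBr3 demethylation then uncovers the eleven masked hydroxyls.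

Key step: step 6

Assumption: the target carries no stereodescriptor, so the B–C axis (four ortho oxygens, both rings unsymmetrical) is formed without control and no stereocentre has to be set; rings are lettered A (terminal ring on b1), B, C (brominated ring), D.

Step 1
Reactants: 1 1,3,5-trimethoxybenzene; 2 lead tetraacetate
Product: 3 2,4,6-trimethoxyphenyllead triacetate
Conditions: Pb(OAc)4 (1.0 equiv), CHCl3, rt, dark
Reagents that add atoms: none
Why: Direct electrophilic plumbation, in which the triply activated ring of 1 attacks tetravalent lead at a carbon flanked by two methoxy groups and loses a proton with acetate, a known entry to this reagent that stops at one aryl group because the aryllead triacetate is a far weaker electrophile than Pb(OAc)4.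

Step 2
Reactants: 1 1,3,5-trimethoxybenzene
Product: 4 1,3,5-tribromo-2,4,6-trimethoxybenzene
Conditions: Br2 (3.2 equiv), CH2Cl2, 0 °C to rt
Reagents that add atoms: bromine, BrBr
Why: Exhaustive electrophilic aromatic bromination of a phloroglucinol trimethyl ether, in which all three ring positions are equivalent and each is activated by three methoxy groups, so no regiochemical question arises.

Step 3
Reactants: 4 1,3,5-tribromo-2,4,6-trimethoxybenzene (3 equiv); 5 2,4,6-trimethoxyphenylboronic acid
Product: 6 3,5-dibromo-2,2',4,4',6,6'-hexamethoxybiphenyl (rings C and D; both bromines on ring C)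
Conditions: Pd(OAc)2 (cat.), SPhos, K3PO4, toluene/H2O, 90 °C
Reagents that add atoms: none
Why: Suzuki–Miyaura coupling with SPhos-ligated zerovalent palladium, a catalyst type established for tetra-ortho-substituted biaryls and 2,6-dialkoxyarylboronic acids; the three C–Br bonds of 4 are equivalent so only one mono-coupled product can form, and the threefold excess of recoverable 4, which should add oxidatively faster than the more electron-rich 6, holds the reaction at one coupling.

Step 4
Reactants: 6 3,5-dibromo-2,2',4,4',6,6'-hexamethoxybiphenyl
Product: 8 (5-bromo-2,2',4,4',6,6'-hexamethoxybiphenyl-3-yl)boronic acid, via aryllithium 7 (not isolated)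
Conditions: n-BuLi (1.05 equiv), THF, −78 °C; B(OMe)3, −78 °C to rt; aq NH4Cl
Reagents that add atoms: trimethyl borate, COB(OC)OC; water, O
Why: Bromine–lithium exchange followed by borylation, in which the two equivalent bromines of 6 give with one equivalent of n-BuLi the single aryllithium 7, which is flanked by two methoxy groups, has no ortho halogen from which an aryne could form, and is trapped by B(OMe)3 before hydrolysis at near-neutral pH to spare the protodeboronation-prone boronic acid.

Step 5
Reactants: 8 (5-bromo-2,2',4,4',6,6'-hexamethoxybiphenyl-3-yl)boronic acid; 2 lead tetraacetate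
Product: 9 (5-bromo-2,2',4,4',6,6'-hexamethoxybiphenyl-3-yl)lead triacetate (rings C and D, lead on c1)
Conditions: Pb(OAc)4 (0.95 equiv), Hg(OAc)2 (cat.), CHCl3, rt
Reagents that add atoms: none
Why: Boron–lead exchange (Hg(OAc)2-catalysed transmetalation of an arylboronic acid with Pb(OAc)4), in which ipso substitution at the carbon–boron bond should be much faster than C–H plumbation of ring D, a slight deficit of Pb(OAc)4 keeps free tetravalent lead oxidant out of the arylation, and the aryl bromide is inert.

Step 6
Reactants: 10 3,5-dimethoxyphenol (1.3 equiv); 9 (5-bromo-2,2',4,4',6,6'-hexamethoxybiphenyl-3-yl)lead triacetate; 3 2,4,6-trimethoxyphenyllead triacetate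
Product: 12 2-(5-bromo-2,2',4,4',6,6'-hexamethoxybiphenyl-3-yl)-3,5-dimethoxy-6-(2,4,6-trimethoxyphenyl)phenol (bromo quaterphenyl undecamethyl ether, b6 hydroxyl free), via monoaryl phenol 11 (not isolated)
Conditions: 9 (1.0 equiv), pyridine, CHCl3, 40 °C; then 3 (3 equiv), 60 °C
Reagents that add atoms: none
Why: Pyridine-assisted exchange of an acetate on tetravalent lead of 9 by phenol 10 gives an aryloxy(aryl)lead diacetate, ligand coupling then moves the ring C aryl group from lead to the ortho carbon b5 as lead falls to divalent Pb(OAc)2, and the cyclohexadienone tautomerises to phenol 11; the same sequence with 3 arylates the other ortho carbon b1 and gives 12. The closest known reaction is the Pinhey ortho-arylation of phenols with aryllead triacetates and pyridine, in which 3,5-disubstituted phenols are known to accept two ortho aryl groups and 2,6-dimethoxy-substituted aryllead reagents are established donors for hindered biaryls. No ring is closed and no stereocentre is set, the B–C axis being formed without control. Ortho must win over para and over O-arylation, which the intramolecular delivery from oxygen-bound lead secures, since only b1 and b5 are within reach and b3 keeps its hydrogen. The first coupling must stop at one aryl group and the two aryl groups must differ, which is secured by letting the scarce reagent 9 meet a slight excess of 10 first and then forcing the slower coupling of the hindered phenol 11 with an excess of the cheap reagent 3, leftover 10 ending as a bromine-free terphenyl that is easily removed. A third arylation of 12 would need a quaternary dienone carbon between two aryl groups and is not expected, and the aryl bromide is inert to the lead reagents.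

Step 7
Reactants: 12 bromo quaterphenyl undecamethyl ether with free b6 hydroxyl
Product: 13 4-(5-bromo-2,2',4,4',6,6'-hexahydroxybiphenyl-3-yl)-2-(2,4,6-trihydroxyphenyl)benzene-1,3,5-triol (target)
Conditions: BBr3 (excess), CH2Cl2, −78 °C to rt; then H2O, 0 °C
Reagents that add atoms: none
Why: Lewis acid ether cleavage, in which BBr3 coordinates each methoxy oxygen and bromide removes the methyl group as bromomethane, a reagent that leaves aryl bromides and biaryl bonds intact, and the cold aqueous quench frees the dodecaphenol from its borate esters while limiting acid-promoted bromine migration.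

Compound list
1 | 1,3,5-trimethoxybenzene | COc1cc(OC)cc(OC)c1 | starting material
2 | lead tetraacetate, Pb(OAc)4 | CC(=O)O[Pb](OC(C)=O)(OC(C)=O)OC(C)=O | starting material
3 | 2,4,6-trimethoxyphenyllead triacetate | COc1cc(OC)c([Pb](OC(C)=O)(OC(C)=O)OC(C)=O)c(OC)c1 | intermediate
4 | 1,3,5-tribromo-2,4,6-trimethoxybenzene | COc1c(Br)c(OC)c(Br)c(OC)c1Br | intermediate
5 | 2,4,6-trimethoxyphenylboronic acid | COc1cc(OC)c(B(O)O)c(OC)c1 | starting material
6 | 3,5-dibromo-2,2',4,4',6,6'-hexamethoxybiphenyl | COc1cc(OC)c(-c2c(OC)c(Br)c(OC)c(Br)c2OC)c(OC)c1 | intermediate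
7 | (5-bromo-2,2',4,4',6,6'-hexamethoxybiphenyl-3-yl)lithium | COc1cc(OC)c(-c2c(OC)c(Br)c(OC)c([Li])c2OC)c(OC)c1 | intermediate (not isolated)
8 | (5-bromo-2,2',4,4',6,6'-hexamethoxybiphenyl-3-yl)boronic acid | COc1cc(OC)c(-c2c(OC)c(Br)c(OC)c(B(O)O)c2OC)c(OC)c1 | intermediate
9 | (5-bromo-2,2',4,4',6,6'-hexamethoxybiphenyl-3-yl)lead triacetate | COc1cc(OC)c(-c2c(OC)c(Br)c(OC)c([Pb](OC(C)=O)(OC(C)=O)OC(C)=O)c2OC)c(OC)c1 | intermediate
10 | 3,5-dimethoxyphenol | COc1cc(O)cc(OC)c1 | starting material
11 | 2-(5-bromo-2,2',4,4',6,6'-hexamethoxybiphenyl-3-yl)-3,5-dimethoxyphenol | COc1cc(O)c(-c2c(OC)c(Br)c(OC)c(-c3c(OC)cc(OC)cc3OC)c2OC)c(OC)c1 | intermediate (not isolated)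
12 | 2-(5-bromo-2,2',4,4',6,6'-hexamethoxybiphenyl-3-yl)-3,5-dimethoxy-6-(2,4,6-trimethoxyphenyl)phenol | COc1cc(OC)c(-c2c(OC)cc(OC)c(-c3c(OC)c(Br)c(OC)c(-c4c(OC)cc(OC)cc4OC)c3OC)c2O)c(OC)c1 | intermediate
13 | 4-(5-bromo-2,2',4,4',6,6'-hexahydroxybiphenyl-3-yl)-2-(2,4,6-trihydroxyphenyl)benzene-1,3,5-triol | Oc1cc(O)c(-c2c(O)cc(O)c(-c3c(O)c(Br)c(O)c(-c4c(O)cc(O)cc4O)c3O)c2O)c(O)c1 | target

Total step count: 7
Longest linear sequence: 6 steps (steps 2, 3, 4, 5, 6 and 7, from 1,3,5-trimethoxybenzene).

Steps most likely to fail

Step 6. The first ligand coupling may run on to a second aryl group of the same kind, or the slower coupling at the hindered phenol 11 may be outrun by decomposition of the lead reagent, so that statistical mixtures of polyaryls result. The fallback sets out from 5 and 6 and comes back to the route at 13; it replaces ligand coupling by cross-coupling throughout. Boronic acid 5 is coupled with commercial 2-bromo-1,3,5-trimethoxybenzene under the step 3 conditions to give 2,2',4,4',6,6'-hexamethoxybiphenyl F1. One of its four equivalent C–H bonds, each flanked by two methoxy groups, is lithiated (n-BuLi, TMEDA, THF, 0 °C) to the 3-lithio biphenyl F2, and B(OMe)3 followed by near-neutral hydrolysis gives (2,2',4,4',6,6'-hexamethoxybiphenyl-3-yl)boronic acid F3. Suzuki–Miyaura coupling of F3 with an excess of dibromide 6 (Pd(OAc)2, SPhos, K3PO4), whose two C–Br bonds are equivalent, should give the bromo quaterphenyl dodecamethyl ether F4. BBr3 under the step 7 conditions then cleaves twelve ethers to 13.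

Step 3. Protodeboronation of 5 may outpace the hindered transmetalation, or coupling may continue to a terphenyl. The fallback sets out from 10 and 3 and comes back at 6; it makes the C–D bond by ligand coupling instead. An excess of 10 with 3 and pyridine in CHCl3 should give 3,5-dimethoxy-2-(2,4,6-trimethoxyphenyl)phenol F5. As its phenoxide (Br2, 2 equiv, aqueous NaOH/THF, 0 °C) only the phenol ring is brominated, at both free positions, to 4,6-dibromo-3,5-dimethoxy-2-(2,4,6-trimethoxyphenyl)phenol F6. O-Methylation (MeI, K2CO3, acetone) gives 6.

Step 5. Protodeboronation of the electron-rich boronic acid, or competing C–H plumbation of ring D (the reactivity used in step 1), may leave a lead reagent of poor purity that then oxidises the phenol in step 6. The fallback sets out from 6 and comes back at 9; it relays through tin, so that no protodeboronation-prone intermediate is handled. Aryllithium 7, generated as in step 4, is quenched with Bu3SnCl to give the chromatographically stable tributyl(5-bromo-2,2',4,4',6,6'-hexamethoxybiphenyl-3-yl)stannane F7. Tin–lead exchange with Pb(OAc)4 (Hg(OAc)2 cat., CHCl3) then gives 9 from rigorously purified material.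

Further compounds
F1 | step 6 | 2,2',4,4',6,6'-hexamethoxybiphenyl | COc1cc(OC)c(-c2c(OC)cc(OC)cc2OC)c(OC)c1
F2 | step 6 | (2,2',4,4',6,6'-hexamethoxybiphenyl-3-yl)lithium | COc1cc(OC)c(-c2c(OC)cc(OC)c([Li])c2OC)c(OC)c1
F3 | step 6 | (2,2',4,4',6,6'-hexamethoxybiphenyl-3-yl)boronic acid | COc1cc(OC)c(-c2c(OC)cc(OC)c(B(O)O)c2OC)c(OC)c1
F4 | step 6 | bromo quaterphenyl dodecamethyl ether (permethylated 13) | COc1cc(OC)c(-c2c(OC)cc(OC)c(-c3c(OC)c(Br)c(OC)c(-c4c(OC)cc(OC)cc4OC)c3OC)c2OC)c(OC)c1
F5 | step 3 | 3,5-dimethoxy-2-(2,4,6-trimethoxyphenyl)phenol | COc1cc(O)c(-c2c(OC)cc(OC)cc2OC)c(OC)c1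
F6 | step 3 | 4,6-dibromo-3,5-dimethoxy-2-(2,4,6-trimethoxyphenyl)phenol | COc1c(Br)c(O)c(-c2c(OC)cc(OC)cc2OC)c(OC)c1Br
F7 | step 5 | tributyl(5-bromo-2,2',4,4',6,6'-hexamethoxybiphenyl-3-yl)stannane | CCCC[Sn](CCCC)(CCCC)c1c(OC)c(Br)c(OC)c(-c2c(OC)cc(OC)cc2OC)c1OC
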